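## Retrosynthetic overview

- **Structural feature:** quaternary C10 (rings A/B) carries the C20 carbonyl and is bonded to C9. C9 is allylic to C8 once ring C is read as its 13-oxo-Δ8(14) form. An ester C20(=O)–O–C14 therefore puts C10 and C9 at the two ends of a [3,3] array, and the C5 acetate carbon C6 is then one 5-exo closure away from C8.
- **Disconnections:** C20 CHO from C20 CO2H. Ring D at C13–C16 (ketyl–alkyne). Ring B at C6–C8 (cationic Michael closure on an allylic ketal) together with C9–C10 (Ireland–Claisen) in a single operation. Then the ester C20–O–C14.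
- **Fragments:** the ring-A acid comes from dimethyl glutaconate and the Nazarov reagent (double Michael, C4 methylation, enzymatic C3 reduction/resolution, ester differentiation through the C7/C20 anhydride). The ring-C allylic alcohol comes from cyclohexane-1,2-dione monoketal and TMS-propargyl bromide.
- **Ring order:** A is built, C is bought, B is closed in the key step that also joins A to C, and D is closed last.

Key step: step 13

Remark: gibberellin numbering (C1–C20) and α/β faces are used for all intermediates. The target is written and made as the open 20-oxo form, which may equilibrate with its 19,20-lactol tautomer.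
Remark: metal enolates and carboxylate salts are treated as reactive forms of the numbered compounds and get no number of their own.

## Route

Step 1
Reactants: 1 dimethyl (E)-glutaconate; 2 methyl 3-oxopent-4-enoate (Nazarov reagent)
Product: 3 (±)-dimethyl 2-(2-methoxy-2-oxoethyl)-4-oxocyclohexane-1,3-dicarboxylate (ring A; C4 and C10 epimerisable)
Conditions: Cs2CO3 (20 mol%), CH2Cl2, 0 °C → rt, slow addition of 2 to 1
Reagents that add atoms: none
Why: Base-catalysed double Michael annulation with the Nazarov reagent: the delocalised anion of 1 adds through C10 to the vinyl ketone (C10–C1) and the β-keto ester carbon C4 then closes 6-exo-trig on the remaining enoate carbon C5 (the opposite order gives the same ring), slow addition of 2 limits its self-condensation, and no stereocentre needs control because C4 and C10 are epimerisable and the material is racemic.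

Step 2
Reactants: 3 keto triester
Product: 4 (±)-C4-methyl keto triester, C18 methyl trans to the C5 acetate arm (4β-Me, 4α-CO2Me, 5β-H; C10 epimers)
Conditions: MeI, K2CO3, acetone, rt
Reagents that add atoms: methyl iodide CI
Why: C-alkylation of a β-keto ester enolate: allylic strain with the C4 ester tips the C5 acetate arm axial, so MeI enters axially on the opposite face and sets C4 relative to C5, while carbonate is too weak to touch C6 or C10.

Step 3
Reactants: 4 (±)-C4-methyl keto triester
Product: 5 (3S,4S,5S)-hydroxy triester (3β-OH axial; single enantiomer; C10 epimers)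
Conditions: (S)-selective ketoreductase (chosen by panel screening), NADP+ (cat.), i-PrOH, phosphate buffer pH 7, DMSO (5 vol%), 30 °C, stopped at about half conversion
Reagents that add atoms: none
Why: Enzymatic ketone reduction run as a kinetic resolution: hydride is delivered to one face of C3 only, so the (4S,5S)-ketone should give the (3S)-alcohol while its mirror image stays as ketone or gives a chromatographically distinct diastereomer, which fixes C3 and the absolute configuration of C4 and C5 together.

Step 4
Reactants: 5 hydroxy triester
Product: 6 3-O-TBS triester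
Conditions: TBSOTf, 2,6-lutidine, CH2Cl2, 0 °C
Reagents that add atoms: tert-butyldimethylsilyl triflate CC(C)(C)[Si](C)(C)OS(=O)(=O)C(F)(F)F
Why: Silyl ether formation with the triflate, which an axial alcohol next to a quaternary carbon requires, and which blocks retro-aldol cleavage of C3–C4 in every later basic step.

Step 5
Reactants: 6 3-O-TBS triester
Product: 7 C7,C20-diacid C19-methyl ester
Conditions: LiOH (4 equiv), THF–MeOH–H2O, 40 °C; then 1 M HCl to pH 3, 0 °C
Reagents that add atoms: lithium hydroxide [Li+].[OH-]
Why: Chemoselective saponification: the primary C7 and secondary C20 esters are hydrolysed, whereas the C19 ester on quaternary C4 beside the silyl ether resists acyl attack and has no α-hydrogen through which the OTBS group could be eliminated.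

Step 6
Reactants: 7 diacid
Product: 8 cyclic C7/C20 anhydride (six-membered, fused at C5–C10)
Conditions: Ac2O, toluene, 80 °C
Reagents that add atoms: none
Why: Dehydrative closure of a 1,5-diacid to a glutaric-type anhydride, possible for both C10 epimers, so the undefined C10 centre causes no loss.

Step 7
Reactants: 8 cyclic anhydride
Product: 9 ring-A acid (C20 CO2H free; C7 and C19 methyl esters; 3β-OTBS)
Conditions: MeOH, DMAP (cat.), CH2Cl2, 0 °C → rt
Reagents that add atoms: methanol CO
Why: Regioselective anhydride alcoholysis: methanol attacks the C7 carbonyl flanked by a CH2 rather than the C20 carbonyl on the ring methine, which leaves C20 as the only free acid.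

Step 8
Reactants: 10 1,4-dioxaspiro[4.5]decan-6-one
Product: 12 1,4-dioxaspiro[4.5]dec-7-en-6-one, via trimethylsilyl enol ether 11 (not isolated)
Conditions: LDA, THF, −78 °C; TMSCl; then Pd(OAc)2 (10 mol%), O2 (1 atm), DMSO, rt
Reagents that add atoms: chlorotrimethylsilane C[Si](C)(C)Cl (silicon of 11 only)
Why: Saegusa–Ito dehydrogenation in its aerobic catalytic form: only one α-carbon (C8) carries hydrogen, so the enol silane is a single regioisomer, and the neutral medium spares the dioxolane.

Step 9
Reactants: 12 enone ketal; 13 3-bromo-1-(trimethylsilyl)propyne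
Product: 14 (±)-7-[3-(trimethylsilyl)prop-2-ynyl]-1,4-dioxaspiro[4.5]dec-8-en-6-one (β,γ-enone, propargyl on C8)
Conditions: LDA (1.1 equiv), THF, −78 °C, slow inverse addition of 12; then 13, −78 → −20 °C
Reagents that add atoms: none
Why: Deconjugative α-alkylation of an extended enolate: the α′ carbon is the ketal carbon and has no hydrogen, so the amide can only remove a γ-hydrogen (C11), and the dienolate reacts with the reactive propargylic bromide at its α-carbon C8.

Step 10
Reactants: 14 β,γ-enone
Product: 15 7-[3-(trimethylsilyl)prop-2-ynyl]-1,4-dioxaspiro[4.5]dec-7-en-6-one (C8=C9 enone, C14 ketone, C13 ketal)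
Conditions: DBU (0.2 equiv), CH2Cl2, rt
Reagents that add atoms: none
Why: Base-catalysed reconjugation through the same dienolate with protonation at C11 gives the more stable trisubstituted conjugated enone, and DBU is too weak to metalate the C15 methylene.

Step 11
Reactants: 15 propargyl enone ketal
Product: 16 (6R)-7-[3-(trimethylsilyl)prop-2-ynyl]-1,4-dioxaspiro[4.5]dec-7-en-6-ol ((14R)-allylic alcohol)
Conditions: (R)-selective ketoreductase (panel screening), NADP+ (cat.), i-PrOH, phosphate buffer pH 7, 30 °C
Reagents that add atoms: none
Why: Enzymatic asymmetric 1,2-reduction sets C14, and it is preferred to an oxazaborolidine reduction because both flanks of the ketone (spiro-ketal carbon and α-substituted alkene) are bulky near the carbonyl lone pairs, whereas an enzyme pocket can tell the flat long propargyl-alkene side from the compact dioxolane.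

Step 12
Reactants: 9 ring-A acid; 16 (14R)-allylic alcohol
Product: 18 ester joining C20 of the ring-A acid to O14 of the ring-C alcohol (14R; C10 epimers), via mixed trichlorobenzoic anhydride 17 (not isolated)
Conditions: 2,4,6-trichlorobenzoyl chloride, Et3N, toluene, rt; then 16, DMAP, toluene, rt → 40 °C
Reagents that add atoms: 2,4,6-trichlorobenzoyl chloride O=C(Cl)c1c(Cl)cc(Cl)cc1Cl (aroyl group of 17 only)
Why: Yamaguchi esterification couples a hindered secondary acid with a hindered secondary alcohol without touching the C14–O bond, and any epimerisation at C10 is harmless because that centre is erased in the next step.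

Step 13
Reactants: 18 C20–O–C14 ester
Product: 22 tricyclic A/B/C keto acid (13-oxo; C20 CO2H; C7 and C19 methyl esters; 3β-OTBS; TMS-propargyl on C8β; 5β-H; 9β-H; 6β-CO2Me), via bis(silyl ketene acetal) 19 (not isolated), via rearranged silyl ester 20 (not isolated), via cyclised enol ether 21 (not isolated)
Conditions: LDA (2.3 equiv), THF, −78 °C; TMSCl (3 equiv), −78 °C → rt, then 65 °C; volatiles off in vacuo, pentane, cannula filtration from LiCl, CH2Cl2, TMSOTf (0.3 equiv), −78 → −30 °C; then 1 M HCl–THF, 0 °C → rt
Reagents that add atoms: chlorotrimethylsilane C[Si](C)(C)Cl (silyl groups of 19, 20 and 21); water O (carbonyl oxygen at C13 of 22)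
Why: Proposed new method: double deprotonation and silylation give ketene acetals at C10=C20 and C6=C7, only the allylic one undergoes the Ireland–Claisen [3,3] shift on warming (C9–C10 made, C14–O broken, alkene moved to C8=C14), catalytic TMSOTf then opens the now allylic dioxolane to a 1-alkoxyallyl cation that the surviving C6=C7 ketene acetal captures at C8, and aqueous acid converts enol ether and silyl ester 21 into ketone and acid 22. The closest known reactions are the Ireland–Claisen rearrangement of cyclohex-2-enyl esters of α-branched acids to quaternary carbons and the Lewis-acid Mukaiyama–Michael addition of silyl ketene acetals to α,β-unsaturated ketals, and what is new is their coupling in one telescoped operation in which the first reaction creates the acceptor of the second. Ring B (C5–C6–C8–C9–C10) closes 5-exo-trig, C8 being the ring atom and C14 the exocyclic end of the cationic π system. C9 is set by suprafacial transfer from the (14R)-carbinol, C10 by equatorial bond formation on the β face of ring A away from the axial 4α-ester and anti to the C5 arm, C8 by the short tether C9–C10–C5–C6 that reaches only the face of ring C already carrying C10 (cis B/C), and C6 by allylic strain, H5 eclipsing the ketene acetal so that C7 ends syn to H5 (6β, also the more stable epimer). The selectivity the step needs is the C10 face, and because the old C10 centre is erased and chair and boat arrays of cyclohexenyl esters lie close in energy, either ketene acetal geometry can follow the face preference imposed by ring A. Chemoselectivity rests on C19 having no α-hydrogen, on every conceivable Dieckmann closure being four-membered, on the ketal keeping enone protons out of the base step, and on the limited base charge leaving the C15 methylene alone.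

Step 14
Reactants: 22 tricyclic keto acid
Product: 23 terminal-alkyne keto acid (prop-2-ynyl on C8)
Conditions: K2CO3 (2 equiv), MeOH, rt; then 1 M HCl to pH 3, 0 °C
Reagents that add atoms: none
Why: Carbonate-mediated methanolysis of the alkynylsilane (protiodesilylation), too mild to enolise the C7 ester or to start a retro-Michael opening of C6–C8 through the C13 ketone, so no stereocentre changes.

Step 15
Reactants: 23 terminal-alkyne keto acid
Product: 24 tetracyclic 13-hydroxy-16-ene C20 acid (C7 and C19 methyl esters, 3β-OTBS)
Conditions: LiHMDS (1.0 equiv), THF, −78 °C; then added to SmI2 (5 equiv), HMPA, t-BuOH (3 equiv), THF, 0 °C → rt; 0.5 M HCl work-up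
Reagents that add atoms: none
Why: SmI2–HMPA ketyl–alkyne reductive cyclisation of a γ-ethynyl ketone, 5-exo-dig (C13–C16), in which the axial β-propargyl arm on C8 can reach only one face of C13 and thus sets that centre, the acid being masked as its lithium salt so that it does not protonate the ketyl before ring closure.

Step 16
Reactants: 24 tetracyclic hydroxy acid
Product: 26 C20 aldehyde (C7 and C19 methyl esters; 3β-OTBS; 13-OH), via C20 acid chloride 25 (not isolated)
Conditions: 1-chloro-N,N,2-trimethylprop-1-en-1-amine (1.1 equiv), CH2Cl2, 0 °C; then THF, LiAlH(Ot-Bu)3 (up to 2.1 equiv, in portions), −78 °C; Rochelle salt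
Reagents that add atoms: 1-chloro-N,N,2-trimethylprop-1-en-1-amine CC(C)=C(Cl)N(C)C (chlorine of 25 only)
Why: Neutral acid chloride formation followed by partial reduction with the bulky alkoxyaluminium hydride: C20 is the only free acid and hence the only acyl group activated, and stopping at the aldehyde level avoids a C20 carbinol or alkoxide, which would lactonise at once onto the 1,3-diaxial C19 ester.

Step 17
Reactants: 26 C20 aldehyde diester
Product: 27 3-O-TBS 20-oxo 7,19-diacid
Conditions: KOH (excess), dioxane–H2O (no alcohol), 85 °C, Ar; then 1 M HCl to pH 3, 0 °C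
Reagents that add atoms: potassium hydroxide [K+].[OH-]
Why: Saponification in which the hindered C19 ester is cleaved with anchimeric assistance (hydroxide adds to the 1,3-diaxial formyl group, the hydrate anion acylates itself to the 19,20-lactol lactone, and this opens to the carboxylate), the C7 ester hydrolyses normally at this temperature, the aldehyde has no α-hydrogen, the O3 silyl ether blocks retro-aldol epimerisation, and any 6α-ester would epimerise to the more stable 6β series before it is cleaved.

Step 18
Reactants: 27 3-O-TBS diacid
Product: 28 target CNP0236431.1 (3β,13-dihydroxy-20-oxo-gibberell-16-ene-7,19-dioic acid)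
Conditions: HF·pyridine, pyridine, THF, 0 °C → rt
Reagents that add atoms: none
Why: Fluoride desilylation under buffered, weakly acidic conditions avoids both base-induced C3 epimerisation and the strong-acid Wagner–Meerwein rearrangement of the 13-hydroxy-16-ene C/D unit.

## Compound list

1 | dimethyl (E)-glutaconate | COC(=O)/C=C/CC(=O)OC | starting material
2 | methyl 3-oxopent-4-enoate | C=CC(=O)CC(=O)OC | starting material
3 | (±)-ring-A keto triester | COC(=O)CC1C(C(=O)OC)CCC(=O)C1C(=O)OC | intermediate
4 | (±)-C4-methyl keto triester (relative configuration shown, wanted enantiomer drawn) | COC(=O)C1CCC(=O)[C@@](C)(C(=O)OC)[C@H]1CC(=O)OC | intermediate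
5 | (3S,4S,5S)-hydroxy triester | COC(=O)C1CC[C@H](O)[C@@](C)(C(=O)OC)[C@H]1CC(=O)OC | intermediate
6 | 3-O-TBS triester | COC(=O)C1CC[C@H](O[Si](C)(C)C(C)(C)C)[C@@](C)(C(=O)OC)[C@H]1CC(=O)OC | intermediate
7 | C7,C20-diacid C19-methyl ester | OC(=O)C1CC[C@H](O[Si](C)(C)C(C)(C)C)[C@@](C)(C(=O)OC)[C@H]1CC(=O)O | intermediate
8 | cyclic C7/C20 anhydride | O=C1OC(=O)C2CC[C@H](O[Si](C)(C)C(C)(C)C)[C@@](C)(C(=O)OC)[C@H]2C1 | intermediate
9 | ring-A acid (C20 CO2H) | OC(=O)C1CC[C@H](O[Si](C)(C)C(C)(C)C)[C@@](C)(C(=O)OC)[C@H]1CC(=O)OC | intermediate
10 | 1,4-dioxaspiro[4.5]decan-6-one | O=C1CCCCC12OCCO2 | starting material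
11 | (1,4-dioxaspiro[4.5]dec-6-en-6-yloxy)trimethylsilane | C[Si](C)(C)OC1=CCCCC12OCCO2 | intermediate
12 | 1,4-dioxaspiro[4.5]dec-7-en-6-one | O=C1C=CCCC12OCCO2 | intermediate
13 | 3-bromo-1-(trimethylsilyl)propyne | C[Si](C)(C)C#CCBr | starting material
14 | (±)-β,γ-enone, propargyl on C8 | C[Si](C)(C)C#CCC1C=CCC2(OCCO2)C1=O | intermediate
15 | 2-propargyl enone ketal | C[Si](C)(C)C#CCC1=CCCC2(OCCO2)C1=O | intermediate
16 | (14R)-allylic alcohol | C[Si](C)(C)C#CCC1=CCCC2(OCCO2)[C@@H]1O | intermediate
17 | mixed 2,4,6-trichlorobenzoic anhydride of 9 | O=C(OC(=O)C1CC[C@H](O[Si](C)(C)C(C)(C)C)[C@@](C)(C(=O)OC)[C@H]1CC(=O)OC)c1c(Cl)cc(Cl)cc1Cl | intermediate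
18 | C20–O–C14 ester | C[Si](C)(C)C#CCC1=CCCC2(OCCO2)[C@@H]1OC(=O)C1CC[C@H](O[Si](C)(C)C(C)(C)C)[C@@](C)(C(=O)OC)[C@H]1CC(=O)OC | intermediate
19 | bis(trimethylsilyl ketene acetal) at C10=C20 and C6=C7 | C[Si](C)(C)C#CCC1=CCCC2(OCCO2)[C@@H]1OC(O[Si](C)(C)C)=C1CC[C@H](O[Si](C)(C)C(C)(C)C)[C@@](C)(C(=O)OC)[C@H]1C=C(OC)O[Si](C)(C)C | intermediate
20 | rearranged C20 trimethylsilyl ester, allylic ketal, C6=C7 ketene acetal | C[Si](C)(C)C#CCC1=CC2(OCCO2)CC[C@H]1[C@]1(C(=O)O[Si](C)(C)C)CC[C@H](O[Si](C)(C)C(C)(C)C)[C@@](C)(C(=O)OC)[C@H]1C=C(OC)O[Si](C)(C)C | intermediate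
21 | cyclised C13 2-(trimethylsilyloxy)ethyl enol ether, C20 silyl ester | C[Si](C)(C)C#CC[C@]23C=C(OCCO[Si](C)(C)C)CC[C@H]2[C@]1(C(=O)O[Si](C)(C)C)CC[C@H](O[Si](C)(C)C(C)(C)C)[C@@](C)(C(=O)OC)[C@H]1[C@@H]3C(=O)OC | intermediate
22 | tricyclic A/B/C keto acid | C[Si](C)(C)C#CC[C@]23CC(=O)CC[C@H]2[C@]1(C(=O)O)CC[C@H](O[Si](C)(C)C(C)(C)C)[C@@](C)(C(=O)OC)[C@H]1[C@@H]3C(=O)OC | intermediate
23 | terminal-alkyne keto acid | C#CC[C@]23CC(=O)CC[C@H]2[C@]1(C(=O)O)CC[C@H](O[Si](C)(C)C(C)(C)C)[C@@](C)(C(=O)OC)[C@H]1[C@@H]3C(=O)OC | intermediate
24 | tetracyclic 13-hydroxy-16-ene C20 acid | C=C1C[C@]23C[C@@]1(O)CC[C@H]2[C@]1(C(=O)O)CC[C@H](O[Si](C)(C)C(C)(C)C)[C@@](C)(C(=O)OC)[C@H]1[C@@H]3C(=O)OC | intermediate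
25 | C20 acid chloride | C=C1C[C@]23C[C@@]1(O)CC[C@H]2[C@]1(C(=O)Cl)CC[C@H](O[Si](C)(C)C(C)(C)C)[C@@](C)(C(=O)OC)[C@H]1[C@@H]3C(=O)OC | intermediate
26 | C20 aldehyde, C7/C19 dimethyl ester, 3-O-TBS | C=C1C[C@]23C[C@@]1(O)CC[C@H]2[C@]1(C=O)CC[C@H](O[Si](C)(C)C(C)(C)C)[C@@](C)(C(=O)OC)[C@H]1[C@@H]3C(=O)OC | intermediate
27 | 3-O-TBS 20-oxo 7,19-diacid | C=C1C[C@]23C[C@@]1(O)CC[C@H]2[C@]1(C=O)CC[C@H](O[Si](C)(C)C(C)(C)C)[C@@](C)(C(=O)O)[C@H]1[C@@H]3C(=O)O | intermediate
28 | CNP0236431.1 | C=C1C[C@]23C[C@@]1(O)CC[C@H]2[C@]1(C=O)CC[C@H](O)[C@@](C)(C(=O)O)[C@H]1[C@@H]3C(=O)O | target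

## Step count

Total step count: 18.
Longest linear sequence: 14 steps (steps 1–7, then 12–18). Steps 8–11 form the four-step ring-C branch.

## Steps most likely to fail

**1. Step 13.**
- What may go wrong:
  - erosion of the facial selectivity at C10 in the [3,3] shift;
  - loss of the C6=C7 ketene acetal during the thermal stage;
  - deactivation of the silyl triflate by residual chloride or amine;
  - sluggish bond formation at the fully substituted C8.
- Fallback, from 18 with the two events separated into individually known reactions: the Ireland–Claisen rearrangement is run alone and quenched cold with aqueous citric acid. The silyl ester and ketene acetal are then hydrolysed while the dioxolane stays, which gives the rearranged ketal acid F1.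
- F1 is purified, and a C10 epimer could be removed at this point.
- F1 is then treated with LDA (3.2 equiv) and TMSCl at −78 °C, so that the ketene acetal is made only after the heating is over. This regenerates 20 free of the debris of the first stage.
- 20 is cyclised in CH2Cl2 with catalytic TMSOTf as a separate intramolecular Mukaiyama–Michael reaction on an unsaturated ketal. The route is rejoined at 20 and continues through 21 to 22.

**2. Step 16.**
- What may go wrong: over-reduction to the C20 alkoxide followed by immediate lactonisation onto C19, or capture of the activated C20 acyl group by the neighbouring C19 ester.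
- Fallback, from 24 through the cold acid chloride 25, replacing the metal hydride by a palladium acyl transfer that never generates an alkoxide: EtSH and Et3N convert 25 into the S-ethyl thioester F2.
- A Fukuyama reduction (Et3SiH, Pd/C, acetone, rt, short contact time to spare the 16-ene) then delivers the aldehyde. The route is rejoined at 26.

**3. Step 17.**
- What may go wrong: incomplete cleavage of the hindered C7 ester, degradation of the aldehyde in hot alkali, or loss of the O3 silyl group followed by retro-aldol epimerisation at C3.
- Fallback, from 26, dividing the task by mechanism: LiOH in THF–H2O at rt cleaves only the C19 ester, which alone has formyl assistance, and gives the 19-acid 7-methyl ester F3.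
- With C19 now a carboxylate that cannot trap a thiolate adduct of the aldehyde, the C7 ester is removed by SN2 dealkylation at its methyl group (n-PrSLi, HMPA, rt). Acidic work-up rejoins the route at 27.

## Further compounds

F1 | step 13 | rearranged ketal acid (C20 CO2H, C13 dioxolane, C8=C14, C7 methyl ester) | C[Si](C)(C)C#CCC1=CC2(OCCO2)CC[C@H]1[C@]1(C(=O)O)CC[C@H](O[Si](C)(C)C(C)(C)C)[C@@](C)(C(=O)OC)[C@H]1CC(=O)OC
F2 | step 16 | C20 S-ethyl thioester | C=C1C[C@]23C[C@@]1(O)CC[C@H]2[C@]1(C(=O)SCC)CC[C@H](O[Si](C)(C)C(C)(C)C)[C@@](C)(C(=O)OC)[C@H]1[C@@H]3C(=O)OC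
F3 | step 17 | 20-oxo 19-acid 7-methyl ester, 3-O-TBS | C=C1C[C@]23C[C@@]1(O)CC[C@H]2[C@]1(C=O)CC[C@H](O[Si](C)(C)C(C)(C)C)[C@@](C)(C(=O)O)[C@H]1[C@@H]3C(=O)OC
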